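**Retrosynthetic overview**

1. The target ⇐ its hexabenzyl ether (H2, Pd/C) ⇐ a 3-aryl-3-hydroxyindane (ionic hydrogenation gives C3–H) ⇐ a 3-aryl-indenol (OH-directed hydrogenation of C1=C2), whose carbinol C3 comes from a catalytic enantioselective aryl addition to a flat, achiral 3-aroyl-2-aryl-indenone.
2. Indenone ⇐ allyl 3-aroyl-2-aryl-1-oxoindane-2-carboxylate (Pd, loss of CO2 and propene).
3. Key disconnection: the two aryl–carbon bonds of the five-membered ring, C7a–C1 and C3a–C3, are cut together. Forward, 3,5-bis(benzyloxy)benzyne and the ketone enolate of a γ-keto aryl malonate join in an anionic [3+2] annulation (enolate carbon to the aryne, then aryl anion to an ester).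
4. Enabling feature: in the resorcinol-type benzo ring, C7a is meta and C3a is ortho/para to the oxygens at C4 and C6. In the corresponding aryne the C4 oxygen makes C7a the electrophilic carbon and C3a the carbanionic one, which matches C1 (α to the aroyl ketone, enolate carbon) and C3 (carbonyl level, acyl acceptor).
5. Ring order: all six-membered rings come aromatic from the building blocks; the five-membered ring is the only ring closed, in the key step.

Key step: step 5

Remark: the SMILES is read as the (1R,2R,3R) isomer, with the aroyl group at C1, the 4-hydroxyphenyl at C2 and the 3,5-dihydroxyphenyl at C3 all on one face of the indane. C1 (α to the ketone) is then the less stable epimer, so it is set late and kept away from base.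

**Route**

Step 1
Reactants: 1 diallyl malonate; 2 1-(benzyloxy)-4-iodobenzene
Product: 3 diallyl 2-[4-(benzyloxy)phenyl]malonate
Conditions: CuI (5 mol%), 2-picolinic acid (10 mol%), Cs2CO3 (3 equiv), 1,4-dioxane, 25 → 70 °C
Reagents that add atoms: none
Why: Copper-catalysed α-arylation of a malonate with an aryl iodide; copper, unlike palladium, leaves the allyl esters and the benzyl ether untouched.

Step 2
Reactants: 3 diallyl 2-[4-(benzyloxy)phenyl]malonate; 4 1-[4-(benzyloxy)phenyl]-2-bromoethan-1-one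
Product: 5 diallyl 2-[4-(benzyloxy)phenyl]-2-{2-[4-(benzyloxy)phenyl]-2-oxoethyl}malonate
Conditions: K2CO3, acetone, 25 °C
Reagents that add atoms: none
Why: SN2 alkylation of the aryl malonate anion by the phenacyl bromide; the new quaternary carbon (future C2) has no hydrogen, so the ketone CH2 (future C1) is the only enolisable position in the key step.

Step 3
Reactants: 6 3,5-bis(benzyloxy)phenol
Product: 7 3,5-bis(benzyloxy)-2-bromophenol
Conditions: NBS (1.0 equiv), i-Pr2NH (10 mol%), CH2Cl2, −78 → 0 °C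
Reagents that add atoms: N-bromosuccinimide, O=C1CCC(=O)N1Br
Why: Amine-mediated ortho-selective electrophilic bromination of a phenol; the hydrogen-bonded N-bromoamine should deliver bromine next to OH (C2) and not between the two benzyloxy groups.

Step 4
Reactants: 7 3,5-bis(benzyloxy)-2-bromophenol
Product: 11 3,5-bis(benzyloxy)-2-(trimethylsilyl)phenyl trifluoromethanesulfonate, via silyl ether 8 (not isolated), via aryllithium 9 (not isolated), via lithium phenoxide 10 (not isolated)
Conditions: HMDS, THF, 70 °C, then evaporation; n-BuLi, THF, −100 → −78 °C; Tf2O, −78 → 0 °C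
Reagents that add atoms: hexamethyldisilazane, C[Si](C)(C)N[Si](C)(C)C; trifluoromethanesulfonic anhydride, O=S(=O)(OS(=O)(=O)C(F)(F)F)C(F)(F)F
Why: Standard synthesis of an ortho-silylaryl triflate aryne precursor: O-silylation, bromine–lithium exchange, 1,3 O→C silyl shift (retro-Brook) and O-triflation of the phenoxide.

Step 5
Reactants: 5 diallyl 2-[4-(benzyloxy)phenyl]-2-{2-[4-(benzyloxy)phenyl]-2-oxoethyl}malonate; 11 3,5-bis(benzyloxy)-2-(trimethylsilyl)phenyl trifluoromethanesulfonate
Product: 15 allyl 3-[4-(benzyloxy)benzoyl]-5,7-bis(benzyloxy)-2-[4-(benzyloxy)phenyl]-1-oxo-2,3-dihydro-1H-indene-2-carboxylate (mixture of diastereomers), via potassium enolate 12 (not isolated), via aryne 13 (not isolated), via aryl anion 14 (not isolated)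
Conditions: KHMDS (1.1 equiv), THF, −78 °C; then 11 (1.2 equiv), KF (3 equiv), 18-crown-6 (3 equiv), 0 → 25 °C; H2O work-up
Reagents that add atoms: none
Why: Proposed new method: fluoride-induced 1,2-elimination of 11 gives 3,5-bis(benzyloxy)benzyne 13; the potassium enolate 12 (the only enolate 5 can form) adds through carbon to the aryne carbon meta to oxygen (future C7a), and the aryl anion 14 thus formed at the carbon ortho to oxygen (future C3a) attacks one of the two geminal allyl esters in a 5-exo-trig addition–elimination that expels allyloxide and closes the five-membered ring. The closest known reaction types are the aryne acyl-alkylation of β-dicarbonyl compounds and the nucleophile–aryne–ester annulations that give xanthones and indolin-3-ones; here the same two events (C-arylation of an enolate, acylation of the resulting aryl anion) are merged into a carbocyclic [3+2] annulation. The only ring closed is the cyclopentanone, by anionic 5-exo-trig acyl substitution; C1 and C2 are formed without stereocontrol, which does not matter because both become sp2 in step 6. The step needs (i) regioselective addition to the aryne, secured by the 3-alkoxy group (distorted triple bond, inductively stabilised ortho anion), (ii) a single enolisation site and C-arylation, secured by the quaternary C2, and (iii) 5-exo acylation in preference to 4-exo attack on the aroyl ketone or protonation of 14, favoured by two ester carbonyls within reach of a strain-free five-membered transition state, by THF as a non-acidic solvent and by the irreversible loss of allyloxide. The liberated allyloxide should deprotonate the product at C1, which shields the non-enolisable β-keto ester from retro-Claisen cleavage until work-up.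

Step 6
Reactants: 15 allyl 3-[4-(benzyloxy)benzoyl]-5,7-bis(benzyloxy)-2-[4-(benzyloxy)phenyl]-1-oxo-2,3-dihydro-1H-indene-2-carboxylate
Product: 16 3-[4-(benzyloxy)benzoyl]-5,7-bis(benzyloxy)-2-[4-(benzyloxy)phenyl]-1H-inden-1-one
Conditions: Pd(OAc)2 (5 mol%), dppe (5 mol%), MeCN, 80 °C
Reagents that add atoms: none
Why: Tsuji decarboxylation–dehydrogenation of an allyl β-keto ester: the allylpalladium enolate formed on loss of CO2 undergoes β-hydride elimination of the C1–H, giving the C1=C2 bond and propene and erasing both uncontrolled stereocentres, so that a flat, achiral indenone enters the enantioselective step.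

Step 7
Reactants: 16 3-[4-(benzyloxy)benzoyl]-5,7-bis(benzyloxy)-2-[4-(benzyloxy)phenyl]-1H-inden-1-one; 17 [3,5-bis(benzyloxy)phenyl]boronic acid
Product: 19 {(1R)-5,7-bis(benzyloxy)-1-[3,5-bis(benzyloxy)phenyl]-2-[4-(benzyloxy)phenyl]-1-hydroxy-1H-inden-3-yl}[4-(benzyloxy)phenyl]methanone, via arylzinc 18 (not isolated)
Conditions: 17, Et2Zn, toluene, 60 °C; then Ti(Oi-Pr)4 (1.2 equiv), trans-1,2-bis(hydroxycamphorsulfonamido)cyclohexane ligand (10 mol%, antipode chosen to give the (R)-carbinol), 16, toluene, 0 → 25 °C; H2O work-up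
Reagents that add atoms: none
Why: Titanium/bis(sulfonamide)-catalysed enantioselective aryl transfer from an arylzinc reagent (made by boron–zinc exchange) to a ketone, a reaction type established for aryl ketones and α-substituted cyclic enones: 1,2-addition should occur at the strained, exposed indenone carbonyl and not at the hindered cross-conjugated diaryl ketone, and the chiral titanium complex selects the carbonyl face, setting C3 as the (R)-tertiary alcohol that controls all later stereochemistry.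

Step 8
Reactants: 19 {(1R)-5,7-bis(benzyloxy)-1-[3,5-bis(benzyloxy)phenyl]-2-[4-(benzyloxy)phenyl]-1-hydroxy-1H-inden-3-yl}[4-(benzyloxy)phenyl]methanone
Product: 20 [(1R,2R,3S)-4,6-bis(benzyloxy)-3-[3,5-bis(benzyloxy)phenyl]-2-[4-(benzyloxy)phenyl]-3-hydroxy-2,3-dihydro-1H-inden-1-yl][4-(benzyloxy)phenyl]methanone
Conditions: [Ir(cod)(PCy3)(py)]PF6 (10 mol%), H2 (10–50 bar), CH2Cl2, 25 °C
Reagents that add atoms: none
Why: Hydroxyl-directed hydrogenation of a tetrasubstituted alkene with Crabtree's catalyst: the tertiary allylic OH at C3 binds iridium and both hydrogens add to C1 and C2 from the hydroxyl face, so the aroyl group and the 4-benzyloxyphenyl group become cis to each other and cis to the C3 aryl group, while benzyl ethers and ketone are untouched.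

Step 9
Reactants: 20 [(1R,2R,3S)-4,6-bis(benzyloxy)-3-[3,5-bis(benzyloxy)phenyl]-2-[4-(benzyloxy)phenyl]-3-hydroxy-2,3-dihydro-1H-inden-1-yl][4-(benzyloxy)phenyl]methanone
Product: 21 [(1R,2R,3R)-4,6-bis(benzyloxy)-3-[3,5-bis(benzyloxy)phenyl]-2-[4-(benzyloxy)phenyl]-2,3-dihydro-1H-inden-1-yl][4-(benzyloxy)phenyl]methanone
Conditions: Et3SiH (5 equiv), TFA (5 equiv), CH2Cl2, −40 → −10 °C
Reagents that add atoms: none
Why: Ionic hydrogenation of a tertiary, doubly benzylic alcohol: the C3 cation is strongly stabilised by the ortho/para-dialkoxy ring, and triethylsilane should deliver hydride to the face opposite the neighbouring C2 aryl group (the face the hydroxyl left), giving C3–H cis to C2–H and thus the all-cis array; low temperature and short exposure protect the epimerisable C1 and the benzyl ethers.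

Step 10
Reactants: 21 [(1R,2R,3R)-4,6-bis(benzyloxy)-3-[3,5-bis(benzyloxy)phenyl]-2-[4-(benzyloxy)phenyl]-2,3-dihydro-1H-inden-1-yl][4-(benzyloxy)phenyl]methanone
Product: 22 [(1R,2R,3R)-3-(3,5-dihydroxyphenyl)-4,6-dihydroxy-2-(4-hydroxyphenyl)-2,3-dihydro-1H-inden-1-yl](4-hydroxyphenyl)methanone
Conditions: H2 (1 atm), 10% Pd/C, EtOAc–MeOH, 25 °C
Reagents that add atoms: none
Why: Neutral hydrogenolysis of the six benzyl ethers; with no acid or base present the α-keto stereocentre C1 should not epimerise, and the electron-rich aryl ketone should not be reduced under these mild conditions.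

**Compound list**

1 | diallyl malonate | C=CCOC(=O)CC(=O)OCC=C | starting material
2 | 1-(benzyloxy)-4-iodobenzene | Ic1ccc(OCc2ccccc2)cc1 | starting material
3 | diallyl 2-[4-(benzyloxy)phenyl]malonate | C=CCOC(=O)C(C(=O)OCC=C)c1ccc(OCc2ccccc2)cc1 | intermediate
4 | 1-[4-(benzyloxy)phenyl]-2-bromoethan-1-one | O=C(CBr)c1ccc(OCc2ccccc2)cc1 | starting material
5 | diallyl 2-[4-(benzyloxy)phenyl]-2-{2-[4-(benzyloxy)phenyl]-2-oxoethyl}malonate | C=CCOC(=O)C(CC(=O)c1ccc(OCc2ccccc2)cc1)(C(=O)OCC=C)c1ccc(OCc2ccccc2)cc1 | intermediate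
6 | 3,5-bis(benzyloxy)phenol | Oc1cc(OCc2ccccc2)cc(OCc2ccccc2)c1 | starting material
7 | 3,5-bis(benzyloxy)-2-bromophenol | Oc1cc(OCc2ccccc2)cc(OCc2ccccc2)c1Br | intermediate
8 | [3,5-bis(benzyloxy)-2-bromophenoxy]trimethylsilane (silyl ether) | C[Si](C)(C)Oc1cc(OCc2ccccc2)cc(OCc2ccccc2)c1Br | intermediate
9 | {2,4-bis(benzyloxy)-6-[(trimethylsilyl)oxy]phenyl}lithium (aryllithium) | [Li]c1c(O[Si](C)(C)C)cc(OCc2ccccc2)cc1OCc1ccccc1 | intermediate
10 | lithium 3,5-bis(benzyloxy)-2-(trimethylsilyl)phenolate (lithium phenoxide) | [Li+].[O-]c1cc(OCc2ccccc2)cc(OCc2ccccc2)c1[Si](C)(C)C | intermediate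
11 | 3,5-bis(benzyloxy)-2-(trimethylsilyl)phenyl trifluoromethanesulfonate | C[Si](C)(C)c1c(OS(=O)(=O)C(F)(F)F)cc(OCc2ccccc2)cc1OCc1ccccc1 | intermediate
12 | potassium enolate of 5 | [K+].[O-]C(=CC(C(=O)OCC=C)(C(=O)OCC=C)c1ccc(OCc2ccccc2)cc1)c1ccc(OCc2ccccc2)cc1 | intermediate
13 | 3,5-bis(benzyloxy)benzyne (1,2-didehydro arene) | C1(OCc2ccccc2)=CC(OCc2ccccc2)=CC#C1 | intermediate
14 | potassium aryl anion formed by C-arylation of 12 (carbanion ortho to the benzyloxy group) | [K+].O=C(c1ccc(OCc2ccccc2)cc1)C(C1=[C-]C(OCc2ccccc2)=CC(OCc2ccccc2)=C1)C(C(=O)OCC=C)(C(=O)OCC=C)c1ccc(OCc2ccccc2)cc1 | intermediate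
15 | allyl 3-[4-(benzyloxy)benzoyl]-5,7-bis(benzyloxy)-2-[4-(benzyloxy)phenyl]-1-oxo-2,3-dihydro-1H-indene-2-carboxylate (diastereomer mixture) | C=CCOC(=O)C1(c2ccc(OCc3ccccc3)cc2)C(C(=O)c2ccc(OCc3ccccc3)cc2)c2cc(OCc3ccccc3)cc(OCc3ccccc3)c2C1=O | intermediate
16 | 3-[4-(benzyloxy)benzoyl]-5,7-bis(benzyloxy)-2-[4-(benzyloxy)phenyl]-1H-inden-1-one | O=C1C(c2ccc(OCc3ccccc3)cc2)=C(C(=O)c2ccc(OCc3ccccc3)cc2)c2cc(OCc3ccccc3)cc(OCc3ccccc3)c12 | intermediate
17 | [3,5-bis(benzyloxy)phenyl]boronic acid | OB(O)c1cc(OCc2ccccc2)cc(OCc2ccccc2)c1 | starting material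
18 | [3,5-bis(benzyloxy)phenyl](ethyl)zinc (arylzinc) | CC[Zn]c1cc(OCc2ccccc2)cc(OCc2ccccc2)c1 | intermediate
19 | {(1R)-5,7-bis(benzyloxy)-1-[3,5-bis(benzyloxy)phenyl]-2-[4-(benzyloxy)phenyl]-1-hydroxy-1H-inden-3-yl}[4-(benzyloxy)phenyl]methanone | O=C(c1ccc(OCc2ccccc2)cc1)C1=C(c2ccc(OCc3ccccc3)cc2)[C@](O)(c2cc(OCc3ccccc3)cc(OCc3ccccc3)c2)c2c(OCc3ccccc3)cc(OCc3ccccc3)cc21 | intermediate
20 | [(1R,2R,3S)-4,6-bis(benzyloxy)-3-[3,5-bis(benzyloxy)phenyl]-2-[4-(benzyloxy)phenyl]-3-hydroxy-2,3-dihydro-1H-inden-1-yl][4-(benzyloxy)phenyl]methanone (aroyl, C2 aryl and C3 aryl cis; OH on the other face) | O=C(c1ccc(OCc2ccccc2)cc1)[C@H]1c2cc(OCc3ccccc3)cc(OCc3ccccc3)c2[C@@](O)(c2cc(OCc3ccccc3)cc(OCc3ccccc3)c2)[C@H]1c1ccc(OCc2ccccc2)cc1 | intermediate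
21 | [(1R,2R,3R)-4,6-bis(benzyloxy)-3-[3,5-bis(benzyloxy)phenyl]-2-[4-(benzyloxy)phenyl]-2,3-dihydro-1H-inden-1-yl][4-(benzyloxy)phenyl]methanone (all-cis) | O=C(c1ccc(OCc2ccccc2)cc1)[C@H]1c2cc(OCc3ccccc3)cc(OCc3ccccc3)c2[C@@H](c2cc(OCc3ccccc3)cc(OCc3ccccc3)c2)[C@H]1c1ccc(OCc2ccccc2)cc1 | intermediate
22 | [(1R,2R,3R)-3-(3,5-dihydroxyphenyl)-4,6-dihydroxy-2-(4-hydroxyphenyl)-2,3-dihydro-1H-inden-1-yl](4-hydroxyphenyl)methanone | O=C(c1ccc(O)cc1)[C@H]1c2cc(O)cc(O)c2[C@@H](c2cc(O)cc(O)c2)[C@H]1c1ccc(O)cc1 | target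

**Summary**

Total step count: 10. Longest linear sequence: 8 steps (6 → 7 → 11 → 15 → 16 → 19 → 20 → 21 → 22; the branch from 1 and 2 is equally long).

**Steps most likely to fail**

Step 5 (proposed new method). The aryl anion may close onto the aroyl ketone (four-membered ring, then fragmentation) or be protonated before it acylates; the product enolate may also be arylated a second time by excess aryne. Fallback: the two aryl–carbon bonds are made one after the other by polarity-matched known reactions, setting out from 4 and 17 and returning at 16. Palladium-catalysed cross-coupling of α-bromo ketone 4 with boronic acid 17 (Pd(OAc)2, P(o-tol)3, K3PO4, toluene–H2O) should give the deoxybenzoin 2-[3,5-bis(benzyloxy)phenyl]-1-[4-(benzyloxy)phenyl]ethan-1-one F1, which already holds the C7a–C1 bond. Its sodium enolate (NaH, THF) is alkylated with allyl 2-bromo-2-[4-(benzyloxy)phenyl]acetate (C=CCOC(=O)C(Br)c1ccc(OCc2ccccc2)cc1) to allyl 3-[3,5-bis(benzyloxy)phenyl]-2,4-bis[4-(benzyloxy)phenyl]-4-oxobutanoate F2. Pd(PPh3)4 and morpholine free the acid 3-[3,5-bis(benzyloxy)phenyl]-2,4-bis[4-(benzyloxy)phenyl]-4-oxobutanoic acid F3. Trifluoroacetic anhydride (CH2Cl2, 0 °C) closes the ring by Friedel–Crafts acylation at the ring position ortho and para to the two benzyloxy groups (C3a–C3 bond), giving 3-[4-(benzyloxy)benzoyl]-5,7-bis(benzyloxy)-2-[4-(benzyloxy)phenyl]-2,3-dihydro-1H-inden-1-one F4. DDQ (dioxane, 25 °C) dehydrogenates F4 to 16.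

Step 7. The two flanks of the indenone carbonyl are both sp2 carbons, so the catalyst may discriminate the carbonyl faces poorly; ethyl transfer or addition to the exocyclic ketone may also compete. Fallback: the aryl group is added without asymmetric induction and the enantiomers are separated, setting out from 16 and returning at 19. The organocerium reagent from 1-bromo-3,5-bis(benzyloxy)benzene (t-BuLi, then CeCl3, THF, −78 °C) adds to the indenone carbonyl of 16 to give the racemic indenol, that is 19 together with its enantiomer {(1S)-5,7-bis(benzyloxy)-1-[3,5-bis(benzyloxy)phenyl]-2-[4-(benzyloxy)phenyl]-1-hydroxy-1H-inden-3-yl}[4-(benzyloxy)phenyl]methanone F5. Preparative chromatography on a chiral stationary phase removes F5 and delivers 19.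

Step 9. The C3 cation may be trapped by the cis aroyl oxygen (reductive ether formation) or lose the C2 proton; acid may epimerise C1 or cleave benzyl ethers. Fallback: deoxygenation by elimination and hydrogenation instead of hydride transfer, setting out from 20 and returning at 22. The Burgess reagent (toluene, 50 °C) should remove the C3 hydroxyl and the cis C2 hydrogen by syn elimination to give the indene [(1S)-4,6-bis(benzyloxy)-3-[3,5-bis(benzyloxy)phenyl]-2-[4-(benzyloxy)phenyl]-1H-inden-1-yl][4-(benzyloxy)phenyl]methanone F6. This is hydrogenated at once (H2, Pd/C, EtOAc–MeOH): hydrogen should add to the tetrasubstituted C2=C3 bond from the face opposite the C1 aroyl group while the benzyl ethers are cleaved, giving 22 directly.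

**Further compounds**

F1 | step 5 | 2-[3,5-bis(benzyloxy)phenyl]-1-[4-(benzyloxy)phenyl]ethan-1-one | O=C(Cc1cc(OCc2ccccc2)cc(OCc2ccccc2)c1)c1ccc(OCc2ccccc2)cc1
F2 | step 5 | allyl 3-[3,5-bis(benzyloxy)phenyl]-2,4-bis[4-(benzyloxy)phenyl]-4-oxobutanoate | C=CCOC(=O)C(c1ccc(OCc2ccccc2)cc1)C(C(=O)c1ccc(OCc2ccccc2)cc1)c1cc(OCc2ccccc2)cc(OCc2ccccc2)c1
F3 | step 5 | 3-[3,5-bis(benzyloxy)phenyl]-2,4-bis[4-(benzyloxy)phenyl]-4-oxobutanoic acid | OC(=O)C(c1ccc(OCc2ccccc2)cc1)C(C(=O)c1ccc(OCc2ccccc2)cc1)c1cc(OCc2ccccc2)cc(OCc2ccccc2)c1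
F4 | step 5 | 3-[4-(benzyloxy)benzoyl]-5,7-bis(benzyloxy)-2-[4-(benzyloxy)phenyl]-2,3-dihydro-1H-inden-1-one | O=C1C(c2ccc(OCc3ccccc3)cc2)C(C(=O)c2ccc(OCc3ccccc3)cc2)c2cc(OCc3ccccc3)cc(OCc3ccccc3)c12
F5 | step 7 | {(1S)-5,7-bis(benzyloxy)-1-[3,5-bis(benzyloxy)phenyl]-2-[4-(benzyloxy)phenyl]-1-hydroxy-1H-inden-3-yl}[4-(benzyloxy)phenyl]methanone (enantiomer of 19) | O=C(c1ccc(OCc2ccccc2)cc1)C1=C(c2ccc(OCc3ccccc3)cc2)[C@@](O)(c2cc(OCc3ccccc3)cc(OCc3ccccc3)c2)c2c(OCc3ccccc3)cc(OCc3ccccc3)cc21
F6 | step 9 | [(1S)-4,6-bis(benzyloxy)-3-[3,5-bis(benzyloxy)phenyl]-2-[4-(benzyloxy)phenyl]-1H-inden-1-yl][4-(benzyloxy)phenyl]methanone | O=C(c1ccc(OCc2ccccc2)cc1)[C@H]1c2cc(OCc3ccccc3)cc(OCc3ccccc3)c2C(c2cc(OCc3ccccc3)cc(OCc3ccccc3)c2)=C1c1ccc(OCc2ccccc2)cc1
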